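## Analysis of the target

The target is a trans-fused hydrindane joined through an sp2 carbon to an oxygenated side chain. Ring A is the cyclohexane C3a–C4–C5–C6–C7–C7a with a gem-dimethyl group at C4, and ring B is the cyclopentane C1–C2–C3–C3a–C7a. C1 carries a 1,1-disubstituted alkene (C8=C9H2) whose carbon C8 is bonded to C10; C10 bears an acetoxymethyl group (C11) and C4' of a 3-hydroxy-γ-butyrolactone (O1'–C2'(=O)–C3'(OH)–C4'–C5'H2). There are six stereocentres: C1 (R), C3a (S) and C7a (S) in the bicycle, and C10 (R), C4' (R) and C3' (S) in the side chain. The ring fusion is trans, the C1 substituent is cis to the C7a methyl group, and the C3' hydroxyl is trans to the C10 substituent on the lactone. The two clusters are separated by C8, so neither can control the other. The sensitive groups are the C8=C9 alkene with two tertiary allylic C–H bonds (acid-induced migration; no late hydrogenation, ozonolysis or borane), the α-hydroxy lactone (epimerisation, over-reduction) and the primary acetate next to a free secondary hydroxyl (acyl migration, translactonisation). The hard part of the bicycle is that ring A has no functional group, that quaternary C7a sits next to the C3a methine and 1,3 to quaternary C4, and that ring closure onto a five-membered ring does not favour the trans fusion. The strategy rests on one feature: C3a and C7a are adjacent atoms of ring B whose bonds into ring A (C3a–C4 and C7a–C7) are trans. This is the pattern left when a nucleophile adds to the β-carbon of 2-methylcyclopent-2-enone and the enolate is alkylated anti to the new group.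

## Retrosynthetic reasoning

**30 ⇒ 29 ⇒ 28 (C11–O acyl bond, then O–Si bond).** The acetate goes on last, because it would not survive the organometallic, enolate and hydride steps. In diol 29 the primary C11 hydroxyl is distinguished from the hindered C3' hydroxyl by sterics. Diol 29 comes from silyl ether 28, and the silyl group is chosen to survive every step from 15 onward.

**28 ⇒ 27 ⇒ 26 (lactone C2'–O1' bond, then C5' oxidation level).** Opening the lactone gives hydroxy ester 27. Its C5' hydroxymethyl group is traced to the imide carbonyl of 26, so hydride reduction releases auxiliary 16 and creates the lactone oxygen in one operation. The forward reduction must touch the imide and leave the C2' ester alone, hence the tert-butyl ester.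

**26 ⇒ 23 + 24 (C3'–C4' bond).** This cut is an aldol between boron enolate 25 of imide 23 and glyoxylate 24. It forms C4' and C3' together, with the hydroxyl in place and C2' already at the acid oxidation level. It is preferred to enolate alkylation because the boron aldol and the chelate-controlled conjugate addition that sets C10 use opposite enolate faces for the same auxiliary, which is the C10/C4' relationship the target needs. Alkylation of the same imide would give the wrong C4'.

**23 ⇒ 13 + 20 (C8–C10 bond).** This is the only bond between the two stereo-clusters. Cutting it gives an alkenyl nucleophile (21, then 22) that already contains C8=C9, so no ketone flanked by two tertiary carbons has to be methylenated. The acceptor 20 carries the auxiliary that fixes C10 independently of the hydrindane.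

**20 ⇒ 19 + 15; 19 ⇒ 16 + 17; 15 ⇒ 14.** The enoyl imide is cut at its alkene by cross-metathesis into acryloyl imide 19 and allyl silyl ether 15, both one step from commercial 16, 17 and 14.

**13 ⇒ 12 ⇒ 11 ⇒ 9 ⇒ 8 (C1–C8 bond and the C1 stereocentre).** The alkenyl metal is unmasked from hydrazone 13 of methyl ketone 12. The two side-chain carbons are attached to C1 by olefination of ketone 8 to give 9. The C1 hydrogen is then delivered by hydroboration from the face opposite the C7a methyl group, which gives the cis relationship between the C1 substituent and that methyl.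

**8 ⇒ 7 ⇒ 6 (C6–CO2 bond).** The ester at C6 is only an activating group for the ring closure and is removed by hydrolysis and decarboxylation.

**6 ⇒ 5 (C4–C5 bond, ring A).** Ring A is opened at the bond to the gem-dimethyl carbon. In the forward direction a tertiary radical generated at the isopropenyl group of 5 adds to the acrylate terminus. The ring fusion is not created in this step; it is only carried through.

**5 ⇒ 1 + 2 + 3 (C3a–C4 and C7a–C7).** Both ring-fusion bonds are cut on the monocyclic stage. Conjugate addition of 2 to 1 sets C3a under catalyst control, and alkylation of enolate 4 with 3 sets C7a anti to the new group. The trans fusion is therefore fixed by two intermolecular events from three commercial components.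

## Alternatives that were turned down

**Alternative 1: ring contraction of a trans-decalin.** The C7a–C1 bond is traced to diazoketone A2. On photolysis in an alcohol it loses nitrogen, the quaternary carbon migrates to the carbene carbon, and the ketene is trapped as ester A1.
- For: the trans fusion and both quaternary centres come from a decalin, for which there is reliable access; migration proceeds with retention; A1 already has a carbon substituent on C1. On that last point it is stronger than the chosen route, which needs steps 5 to 7 to attach two carbons to C1.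
- Against: A2 needs an enantiopure trimethyldecalone (several steps), then diazo installation next to a hindered carbonyl, then a photochemical step. The C1 configuration of A1 comes from protonation of a ketene and is not controlled. A1 still has to be turned into a methyl ketone.
- Comparison: this route reaches the stage of 12 in clearly more operations than the seven used here. The chosen strategy offers the bicycle in four steps from commercial materials and a face-selective hydroboration for C1.

**Alternative 2: cationic bicyclisation of an acyclic epoxide.** Bonds C4–C3a and C7a–C1 are formed in one cascade from A4. A Lewis acid opens the epoxide, the E-alkene relays the cation, and the allylsilane terminates to leave C8=C9, giving A3.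
- For: this is the most convergent plan. Two rings, C3a, C7a, C1 and the exocyclic methylene are formed in one step with the side chain complete. It is stronger than the chosen route in step count after the ring-forming event, and it avoids a late fragment coupling.
- Against: A4 is a long synthesis in itself (trisubstituted E-alkene, enantiopure epoxide, allylsilane and a lactone with three stereocentres on one chain). The Lewis acid must select the epoxide in the presence of lactone and acetate carbonyls, which can bind the acid or trap the cation. The five-membered closure that sets C1 against C7a is less ordered than a six-membered one. A3 carries a C5 hydroxyl that the target lacks, and a hindered secondary alcohol next to a quaternary carbon has to be deoxygenated in two further steps.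
- Comparison: the chosen strategy secures the ring system first by two predictable intermolecular events and attaches the side chain under auxiliary control.

**Alternative 3: desymmetrising oxygen insertion into a cyclobutanone.** The lactone O1'–C5' bond is traced to cyclobutanone A6. A chiral Brønsted acid with a peroxide oxidant selects one of the two CH2–CO bonds, which fixes C4' and gives A5.
- For: it is catalytic, needs no auxiliary and builds the lactone late from a robust carbocycle. On atom economy it is stronger than the auxiliary-based steps 12 to 14.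
- Against: it solves only the lactone and presupposes the hydrindane and C10. The two methylene groups of A6 are diastereotopic because of C10, so the catalyst works in a matched or mismatched situation. Such systems discriminate best for 3-aryl cyclobutanones, not branched alkyl ones. The electron-rich C8=C9 alkene is exposed to an acidic peroxide medium. A5 still lacks the C3' hydroxyl.
- Comparison: the chosen route creates C4' and C3' together with the hydroxyl in one aldol step of predictable sense, and the diastereomers are separable.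

Key step: step 1

Assumption: the enantiomer of the ferrocenyl bisphosphine in step 1 is the one that delivers the alkenyl group to the face giving (S) at the β-carbon; if the sense of induction is the reverse, the mirror-image ligand is used.

## Steps

Step 1
Reactants: 1 2-methylcyclopent-2-en-1-one; 2 isopropenylmagnesium bromide; 3 ethyl 2-(bromomethyl)prop-2-enoate
Product: 5 ethyl 2-{[(1S,2S)-1-methyl-5-oxo-2-(prop-1-en-2-yl)cyclopentyl]methyl}prop-2-enoate, via bromomagnesium enolate 4 (not isolated)
Conditions: CuBr·SMe2 (5 mol%), (R)-1-[(SP)-2-(diphenylphosphino)ferrocenyl]ethyldicyclohexylphosphine (6 mol%), t-BuOMe, −78 °C, slow addition of 2; then 3, DMPU, THF, −78 → 0 °C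
Reagents that add atoms: none
Why: The Grignard reagent transmetalates to the chiral copper–bisphosphine complex, which binds enone 1, adds at the β-carbon and reductively eliminates to form C3a–C4, leaving bromomagnesium enolate 4 with its double bond fixed between the carbonyl carbon and the methyl-bearing carbon. The closest known reaction type is the copper-catalysed asymmetric conjugate addition of Grignard reagents to 2-substituted cyclopentenones with alkylation of the enolate; the alkenyl nucleophile is an extension inside that class. Enolate 4 is then alkylated at carbon by allylic bromide 3 (direct and allylic-transposition displacement give the same product), which forms C7a–C7 and the quaternary centre. No ring is closed in this step. The configuration at the future C3a is set by the ligand on copper, and that at the future C7a by the adjacent isopropenyl group, which shields its own face so that 3 enters anti and the two future ring A bonds come out trans. The step needs 1,4- over 1,2-addition (copper catalysis, low temperature, slow addition of 2), a regiodefined enolate (4 is trapped before proton exchange, the polar co-solvent being added only with the very reactive electrophile) and C- over O-alkylation (favoured for a soft allylic bromide).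

Step 2
Reactants: 5 ethyl 2-{[(1S,2S)-1-methyl-5-oxo-2-(prop-1-en-2-yl)cyclopentyl]methyl}prop-2-enoate
Product: 6 ethyl (3aS,7aS)-4,4,7a-trimethyl-1-oxooctahydro-1H-indene-6-carboxylate (both C6 epimers)
Conditions: Fe(acac)3 (30 mol%), PhSiH3, EtOH/ethylene glycol, 60 °C, high dilution
Reagents that add atoms: none
Why: Hydrogen-atom transfer from an iron hydride to the electron-rich isopropenyl group gives a tertiary radical that adds 6-endo to the unsubstituted terminus of the tethered acrylate (intramolecular Giese reaction), forming C4–C5 and the gem-dimethyl carbon; the α-ester radical is then reduced and protonated. The trans ring fusion is already fixed in 5, and the C6 centre is removed in step 4.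

Step 3
Reactants: 6 ethyl (3aS,7aS)-4,4,7a-trimethyl-1-oxooctahydro-1H-indene-6-carboxylate
Product: 7 (3aS,7aS)-4,4,7a-trimethyl-1-oxooctahydro-1H-indene-6-carboxylic acid (both C6 epimers)
Conditions: LiOH, THF/MeOH/H2O, rt; then 1 M HCl
Reagents that add atoms: lithium hydroxide, [Li+].[OH-]
Why: Saponification of an unhindered secondary ethyl ester; the only enolisable position next to the ketone is C2, so no stereocentre of the bicycle can epimerise.

Step 4
Reactants: 7 (3aS,7aS)-4,4,7a-trimethyl-1-oxooctahydro-1H-indene-6-carboxylic acid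
Product: 8 (3aS,7aS)-4,4,7a-trimethyloctahydro-1H-inden-1-one
Conditions: 9-mesityl-10-phenylacridinium tetrafluoroborate (5 mol%), (PhS)2 (10 mol%), i-Pr2NEt (20 mol%), CF3CH2OH, 450 nm LED, rt
Reagents that add atoms: none
Why: Photoredox hydrodecarboxylation: the excited acridinium oxidises the carboxylate, loss of CO2 gives a secondary cyclohexyl radical, and thiophenol formed in the flask returns a hydrogen atom; ketones are inert to these conditions.

Step 5
Reactants: 8 (3aS,7aS)-4,4,7a-trimethyloctahydro-1H-inden-1-one
Product: 9 (1Z,3aS,7aS)-1-ethylidene-4,4,7a-trimethyloctahydro-1H-indene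
Conditions: EtPPh3Br, KOt-Bu, THF, reflux
Reagents that add atoms: ethyltriphenylphosphonium bromide, CC[P+](c1ccccc1)(c1ccccc1)c1ccccc1.[Br-]
Why: Wittig olefination of a cyclopentanone next to a quaternary carbon with a non-stabilised ylide, which forms C1–C8 and brings in C9; the alkene geometry (Z expected) has no consequence because C8 becomes a carbonyl carbon in step 7.

Step 6
Reactants: 9 (1Z,3aS,7aS)-1-ethylidene-4,4,7a-trimethyloctahydro-1H-indene
Product: 11 1-[(1S,3aS,7aS)-4,4,7a-trimethyloctahydro-1H-inden-1-yl]ethan-1-ol, via alkylborane 10 (not isolated)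
Conditions: BH3·SMe2, THF, 0 °C → rt; then NaOH, 30% H2O2, 0 °C → rt
Reagents that add atoms: hydrogen peroxide, OO
Why: Hydroboration–oxidation places boron on the less substituted C8 and hydrogen on C1 from the face opposite the C7a methyl group, so the two-carbon chain on C1 ends up cis to that methyl (the C1 configuration of the target). The carbinol configuration is lost in step 7.

Step 7
Reactants: 11 1-[(1S,3aS,7aS)-4,4,7a-trimethyloctahydro-1H-inden-1-yl]ethan-1-ol
Product: 12 1-[(1S,3aS,7aS)-4,4,7a-trimethyloctahydro-1H-inden-1-yl]ethan-1-one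
Conditions: Dess–Martin periodinane, CH2Cl2, rt
Reagents that add atoms: none
Why: Neutral oxidation of a secondary alcohol to the methyl ketone; C1 is not exposed to base, and the acetyl group cis to the angular methyl is in any case the favoured epimer.

Step 8
Reactants: 12 1-[(1S,3aS,7aS)-4,4,7a-trimethyloctahydro-1H-inden-1-yl]ethan-1-one
Product: 13 N'-{(1E)-1-[(1S,3aS,7aS)-4,4,7a-trimethyloctahydro-1H-inden-1-yl]ethylidene}-2,4,6-tri(propan-2-yl)benzenesulfonohydrazide
Conditions: 2,4,6-triisopropylbenzenesulfonyl hydrazide, HCl (cat.), THF, rt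
Reagents that add atoms: 2,4,6-tri(propan-2-yl)benzenesulfonohydrazide, CC(C)c1cc(C(C)C)c(S(=O)(=O)NN)c(C(C)C)c1
Why: Condensation of a methyl ketone with an arenesulfonyl hydrazide; the sulfonamide nitrogen settles anti to the bulky hydrindanyl group, which is the geometry needed for deprotonation at the methyl group in step 12.

Step 9
Reactants: 14 prop-2-en-1-ol
Product: 15 tert-butyl(diphenyl)(prop-2-en-1-yloxy)silane
Conditions: t-BuPh2SiCl, imidazole, CH2Cl2, rt
Reagents that add atoms: tert-butyl(chloro)diphenylsilane, CC(C)(C)[Si](Cl)(c1ccccc1)c1ccccc1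
Why: Standard silylation of a primary alcohol; this silyl ether is chosen because it survives organocopper, boron triflate, hydride and catalytic acid.

Step 10
Reactants: 16 (4S)-4-benzyl-1,3-oxazolidin-2-one; 17 prop-2-enoyl chloride
Product: 19 (4S)-4-benzyl-3-(prop-2-enoyl)-1,3-oxazolidin-2-one, via lithium oxazolidinide 18 (not isolated)
Conditions: n-BuLi, THF, −78 °C; then 17, −78 → 0 °C
Reagents that add atoms: none
Why: N-Acylation of the lithiated oxazolidinone with an acid chloride at low temperature, which limits polymerisation of the acrylate.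

Step 11
Reactants: 19 (4S)-4-benzyl-3-(prop-2-enoyl)-1,3-oxazolidin-2-one; 15 tert-butyl(diphenyl)(prop-2-en-1-yloxy)silane
Product: 20 (4S)-4-benzyl-3-[(2E)-4-{[tert-butyl(diphenyl)silyl]oxy}but-2-enoyl]-1,3-oxazolidin-2-one
Conditions: second-generation Hoveyda–Grubbs catalyst, RuCl2(H2IMes)(=CH-C6H4-2-Oi-Pr) (5 mol%), 15 (3 equiv), CH2Cl2, 40 °C
Reagents that add atoms: none
Why: Cross-metathesis between an electron-poor acryloyl imide, which does not homodimerise, and an excess of an electron-rich terminal alkene; the conjugated product forms as the E isomer.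

Step 12
Reactants: 13 N'-{(1E)-1-[(1S,3aS,7aS)-4,4,7a-trimethyloctahydro-1H-inden-1-yl]ethylidene}-2,4,6-tri(propan-2-yl)benzenesulfonohydrazide; 20 (4S)-4-benzyl-3-[(2E)-4-{[tert-butyl(diphenyl)silyl]oxy}but-2-enoyl]-1,3-oxazolidin-2-one
Product: 23 (4S)-4-benzyl-3-[(3R)-4-{[tert-butyl(diphenyl)silyl]oxy}-3-{1-[(1R,3aS,7aS)-4,4,7a-trimethyloctahydro-1H-inden-1-yl]ethenyl}butanoyl]-1,3-oxazolidin-2-one, via alkenyllithium 21 (not isolated), via alkenylmagnesium bromide 22 (not isolated)
Conditions: n-BuLi (2.1 equiv), THF, −78 → 0 °C; MgBr2·OEt2, −78 °C; CuBr·SMe2, Me2S, −78 °C; then 20, −78 → −20 °C; aq. NH4Cl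
Reagents that add atoms: none
Why: The Shapiro reaction (double deprotonation at N–H and at the methyl group, loss of sulfinate and nitrogen) gives the 1-substituted alkenyllithium 21 with C8=C9 in place; transmetalation to 22 and then to copper allows 1,4-addition to 20, forming C8–C10. The magnesium-chelated s-cis conformer of the enoyl imide is attacked on the face opposite the benzyl group, which gives (R) at C10.

Step 13
Reactants: 23 (4S)-4-benzyl-3-[(3R)-4-{[tert-butyl(diphenyl)silyl]oxy}-3-{1-[(1R,3aS,7aS)-4,4,7a-trimethyloctahydro-1H-inden-1-yl]ethenyl}butanoyl]-1,3-oxazolidin-2-one; 24 tert-butyl 2-oxoacetate (freshly distilled)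
Product: 26 tert-butyl (2S,3S,4R)-3-{[(4S)-4-benzyl-2-oxo-1,3-oxazolidin-3-yl]carbonyl}-4-({[tert-butyl(diphenyl)silyl]oxy}methyl)-2-hydroxy-5-[(1R,3aS,7aS)-4,4,7a-trimethyloctahydro-1H-inden-1-yl]hex-5-enoate, via dibutylboron enolate 25 (not isolated)
Conditions: Bu2BOTf, i-Pr2NEt, CH2Cl2, 0 °C; then 24, −78 → 0 °C; pH 7 buffer, MeOH, 30% H2O2, 0 °C
Reagents that add atoms: none
Why: Evans syn-aldol reaction: the Z boron enolate 25 reacts with the glyoxylate aldehyde through a Zimmerman–Traxler chair with the auxiliary carbonyl turned away from boron, forming C3'–C4'. The aldehyde therefore enters on the enolate face opposite to that used in chelate-controlled reactions, which gives C4' (S) and, through the syn relationship, C3' (S) with its hydroxyl.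

Step 14
Reactants: 26 tert-butyl (2S,3S,4R)-3-{[(4S)-4-benzyl-2-oxo-1,3-oxazolidin-3-yl]carbonyl}-4-({[tert-butyl(diphenyl)silyl]oxy}methyl)-2-hydroxy-5-[(1R,3aS,7aS)-4,4,7a-trimethyloctahydro-1H-inden-1-yl]hex-5-enoate
Product: 27 tert-butyl (2S,3R,4R)-4-({[tert-butyl(diphenyl)silyl]oxy}methyl)-2-hydroxy-3-(hydroxymethyl)-5-[(1R,3aS,7aS)-4,4,7a-trimethyloctahydro-1H-inden-1-yl]hex-5-enoate
Conditions: LiBH4, MeOH (1 equiv), THF, 0 °C
Reagents that add atoms: none
Why: Reductive removal of the auxiliary from a β-hydroxy imide, which is activated by chelation, turns the imide carbonyl into the C5' hydroxymethyl group; the hindered tert-butyl ester is not reduced and cannot lactonise in the flask, so the hydride never meets a lactone.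

Step 15
Reactants: 27 tert-butyl (2S,3R,4R)-4-({[tert-butyl(diphenyl)silyl]oxy}methyl)-2-hydroxy-3-(hydroxymethyl)-5-[(1R,3aS,7aS)-4,4,7a-trimethyloctahydro-1H-inden-1-yl]hex-5-enoate
Product: 28 (3S,4R)-4-[(2R)-1-{[tert-butyl(diphenyl)silyl]oxy}-3-[(1R,3aS,7aS)-4,4,7a-trimethyloctahydro-1H-inden-1-yl]but-3-en-2-yl]-3-hydroxyoxolan-2-one
Conditions: camphorsulfonic acid (10 mol%), CH2Cl2, rt
Reagents that add atoms: none
Why: Acid-catalysed transesterification of a γ-hydroxy tert-butyl ester closes the five-membered lactone (C2'–O1' bond); only the C5' hydroxyl can reach C2' in a five-membered ring because C11 is still silylated. Catalytic sulfonic acid in a non-ionising solvent should leave the C8=C9 alkene and the silyl ether untouched.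

Step 16
Reactants: 28 (3S,4R)-4-[(2R)-1-{[tert-butyl(diphenyl)silyl]oxy}-3-[(1R,3aS,7aS)-4,4,7a-trimethyloctahydro-1H-inden-1-yl]but-3-en-2-yl]-3-hydroxyoxolan-2-one
Product: 29 (3S,4R)-3-hydroxy-4-[(2R)-1-hydroxy-3-[(1R,3aS,7aS)-4,4,7a-trimethyloctahydro-1H-inden-1-yl]but-3-en-2-yl]oxolan-2-one
Conditions: Bu4NF, AcOH (1:1), THF, 0 °C → rt
Reagents that add atoms: none
Why: Fluoride cleavage of the primary silyl ether; buffering with acetic acid keeps the medium from epimerising C3' or promoting translactonisation.

Step 17
Reactants: 29 (3S,4R)-3-hydroxy-4-[(2R)-1-hydroxy-3-[(1R,3aS,7aS)-4,4,7a-trimethyloctahydro-1H-inden-1-yl]but-3-en-2-yl]oxolan-2-one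
Product: 30 (2R)-2-[(3R,4S)-4-hydroxy-5-oxooxolan-3-yl]-3-[(1R,3aS,7aS)-4,4,7a-trimethyloctahydro-1H-inden-1-yl]but-3-en-1-yl acetate
Conditions: AcCl (1.1 equiv), 2,4,6-collidine, CH2Cl2, −78 °C
Reagents that add atoms: acetyl chloride, CC(Cl)=O
Why: Selective acetylation of a primary alcohol with an acid chloride and a hindered pyridine base at low temperature; the C3' hydroxyl is secondary, flanked by the C4' substituent and deactivated by the lactone carbonyl.

## Compound list

1 | 2-methylcyclopent-2-en-1-one | CC1=CCCC1=O | starting material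
2 | isopropenylmagnesium bromide | CC(=C)[Mg]Br | starting material
3 | ethyl 2-(bromomethyl)prop-2-enoate | C=C(CBr)C(=O)OCC | starting material
4 | bromomagnesium (3S)-2-methyl-3-(prop-1-en-2-yl)cyclopent-1-en-1-olate | C=C(C)[C@@H]1CCC(O[Mg]Br)=C1C | intermediate
5 | ethyl 2-{[(1S,2S)-1-methyl-5-oxo-2-(prop-1-en-2-yl)cyclopentyl]methyl}prop-2-enoate | O=C1CC[C@@H](C(C)=C)[C@]1(C)CC(=C)C(=O)OCC | intermediate
6 | ethyl (3aS,7aS)-4,4,7a-trimethyl-1-oxooctahydro-1H-indene-6-carboxylate (C6 epimers) | O=C1CC[C@H]2C(C)(C)CC(C(=O)OCC)C[C@]12C | intermediate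
7 | (3aS,7aS)-4,4,7a-trimethyl-1-oxooctahydro-1H-indene-6-carboxylic acid (C6 epimers) | O=C1CC[C@H]2C(C)(C)CC(C(=O)O)C[C@]12C | intermediate
8 | (3aS,7aS)-4,4,7a-trimethyloctahydro-1H-inden-1-one | O=C1CC[C@H]2C(C)(C)CCC[C@]12C | intermediate
9 | (1Z,3aS,7aS)-1-ethylidene-4,4,7a-trimethyloctahydro-1H-indene | C/C=C1/CC[C@H]2C(C)(C)CCC[C@]12C | intermediate
10 | {1-[(1R,3aS,7aR)-4,4,7a-trimethyloctahydro-1H-inden-1-yl]ethyl}borane (C1 hydrogen on the face opposite the C7a methyl) | CC(B)[C@H]1CC[C@H]2C(C)(C)CCC[C@]12C | intermediate
11 | 1-[(1S,3aS,7aS)-4,4,7a-trimethyloctahydro-1H-inden-1-yl]ethan-1-ol (carbinol configuration not relevant) | CC(O)[C@H]1CC[C@H]2C(C)(C)CCC[C@]12C | intermediate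
12 | 1-[(1S,3aS,7aS)-4,4,7a-trimethyloctahydro-1H-inden-1-yl]ethan-1-one | CC(=O)[C@H]1CC[C@H]2C(C)(C)CCC[C@]12C | intermediate
13 | N'-{(1E)-1-[(1S,3aS,7aS)-4,4,7a-trimethyloctahydro-1H-inden-1-yl]ethylidene}-2,4,6-tri(propan-2-yl)benzenesulfonohydrazide | C/C(=N\NS(=O)(=O)c1c(C(C)C)cc(C(C)C)cc1C(C)C)[C@H]1CC[C@H]2C(C)(C)CCC[C@]12C | intermediate
14 | prop-2-en-1-ol | C=CCO | starting material
15 | tert-butyl(diphenyl)(prop-2-en-1-yloxy)silane | C=CCO[Si](c1ccccc1)(c1ccccc1)C(C)(C)C | intermediate
16 | (4S)-4-benzyl-1,3-oxazolidin-2-one | O=C1N[C@@H](Cc2ccccc2)CO1 | starting material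
17 | prop-2-enoyl chloride | C=CC(=O)Cl | starting material
18 | lithium (4S)-4-benzyl-2-oxo-1,3-oxazolidin-3-ide | [Li]N1[C@@H](Cc2ccccc2)COC1=O | intermediate
19 | (4S)-4-benzyl-3-(prop-2-enoyl)-1,3-oxazolidin-2-one | C=CC(=O)N1[C@@H](Cc2ccccc2)COC1=O | intermediate
20 | (4S)-4-benzyl-3-[(2E)-4-{[tert-butyl(diphenyl)silyl]oxy}but-2-enoyl]-1,3-oxazolidin-2-one | O=C(/C=C/CO[Si](c1ccccc1)(c1ccccc1)C(C)(C)C)N1[C@@H](Cc2ccccc2)COC1=O | intermediate
21 | {1-[(3aS,7aR)-4,4,7a-trimethyloctahydro-1H-inden-1-yl]ethenyl}lithium (C1 arrangement as in 12) | [Li]C(=C)[C@H]1CC[C@H]2C(C)(C)CCC[C@]12C | intermediate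
22 | bromo{1-[(3aS,7aS)-4,4,7a-trimethyloctahydro-1H-inden-1-yl]ethenyl}magnesium (C1 arrangement as in 12) | Br[Mg]C(=C)[C@H]1CC[C@H]2C(C)(C)CCC[C@]12C | intermediate
23 | (4S)-4-benzyl-3-[(3R)-4-{[tert-butyl(diphenyl)silyl]oxy}-3-{1-[(1R,3aS,7aS)-4,4,7a-trimethyloctahydro-1H-inden-1-yl]ethenyl}butanoyl]-1,3-oxazolidin-2-one | C=C([C@H]1CC[C@H]2C(C)(C)CCC[C@]12C)[C@H](CO[Si](c1ccccc1)(c1ccccc1)C(C)(C)C)CC(=O)N1[C@@H](Cc2ccccc2)COC1=O | intermediate
24 | tert-butyl 2-oxoacetate | O=CC(=O)OC(C)(C)C | starting material
25 | dibutylboron (Z)-enolate of 23 | C=C([C@H]1CC[C@H]2C(C)(C)CCC[C@]12C)[C@H](CO[Si](c1ccccc1)(c1ccccc1)C(C)(C)C)/C=C(\OB(CCCC)CCCC)N1[C@@H](Cc2ccccc2)COC1=O | intermediate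
26 | tert-butyl (2S,3S,4R)-3-{[(4S)-4-benzyl-2-oxo-1,3-oxazolidin-3-yl]carbonyl}-4-({[tert-butyl(diphenyl)silyl]oxy}methyl)-2-hydroxy-5-[(1R,3aS,7aS)-4,4,7a-trimethyloctahydro-1H-inden-1-yl]hex-5-enoate | C=C([C@H]1CC[C@H]2C(C)(C)CCC[C@]12C)[C@H](CO[Si](c1ccccc1)(c1ccccc1)C(C)(C)C)[C@H](C(=O)N1[C@@H](Cc2ccccc2)COC1=O)[C@H](O)C(=O)OC(C)(C)C | intermediate
27 | tert-butyl (2S,3R,4R)-4-({[tert-butyl(diphenyl)silyl]oxy}methyl)-2-hydroxy-3-(hydroxymethyl)-5-[(1R,3aS,7aS)-4,4,7a-trimethyloctahydro-1H-inden-1-yl]hex-5-enoate | C=C([C@H]1CC[C@H]2C(C)(C)CCC[C@]12C)[C@H](CO[Si](c1ccccc1)(c1ccccc1)C(C)(C)C)[C@H](CO)[C@H](O)C(=O)OC(C)(C)C | intermediate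
28 | (3S,4R)-4-[(2R)-1-{[tert-butyl(diphenyl)silyl]oxy}-3-[(1R,3aS,7aS)-4,4,7a-trimethyloctahydro-1H-inden-1-yl]but-3-en-2-yl]-3-hydroxyoxolan-2-one | C=C([C@H]1CC[C@H]2C(C)(C)CCC[C@]12C)[C@H](CO[Si](c1ccccc1)(c1ccccc1)C(C)(C)C)[C@@H]1COC(=O)[C@H]1O | intermediate
29 | (3S,4R)-3-hydroxy-4-[(2R)-1-hydroxy-3-[(1R,3aS,7aS)-4,4,7a-trimethyloctahydro-1H-inden-1-yl]but-3-en-2-yl]oxolan-2-one | C=C([C@H]1CC[C@H]2C(C)(C)CCC[C@]12C)[C@H](CO)[C@@H]1COC(=O)[C@H]1O | intermediate
30 | (2R)-2-[(3R,4S)-4-hydroxy-5-oxooxolan-3-yl]-3-[(1R,3aS,7aS)-4,4,7a-trimethyloctahydro-1H-inden-1-yl]but-3-en-1-yl acetate | C=C([C@H]1CC[C@H]2C(C)(C)CCC[C@]12C)[C@H](COC(C)=O)[C@@H]1COC(=O)[C@H]1O | target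

## Step count and least certain steps

Total: 17 steps. Longest linear sequence: 14 steps (steps 1–8 and 12–17, from 1 to 30); steps 9–11 form a three-step side branch to 20.

**Step 1 (key step).** The most likely failures are insufficient face discrimination by the copper complex with an alkenyl Grignard reagent, and slow alkylation of the hindered magnesium enolate, which allows proton exchange and loss of regiochemistry. Fallback: set out from 1 and 2, run the conjugate addition as before and intercept enolate 4 with chlorotrimethylsilane to give the isolable trimethylsilyl enol ether F1, whose enantiomeric purity can be checked. F1 is cleaved with MeLi in THF to the lithium enolate F2, which is alkylated with 3 in THF/DMPU and returns to the route at 5. Any remaining minor enantiomer becomes a separable diastereomer once the auxiliary is attached in step 12.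

**Step 2.** The tertiary radical may be reduced to an isopropyl group before it reaches the acrylate, or the acrylate may oligomerise. Fallback: set out from 5 and hydrate the isopropenyl group by Mukaiyama hydration (Co(acac)2, PhSiH3, O2) to the tertiary alcohol F3. Acylate with methyl chlorooxoacetate to the mixed oxalate F4 and hydrolyse with CsOH to the cesium oxalate F5. Irradiation with Ir[dF(CF3)ppy]2(dtbbpy)PF6 and visible light releases the same tertiary radical by double decarboxylation under conditions without a competing hydride donor; it cyclises onto the acrylate and returns to the route at 6.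

**Step 12.** The hindered, α-branched alkenylcopper species may add sluggishly, the alkenyllithium may be protonated before transmetalation, and the stereocentre at C1 may erode the facial preference set by the auxiliary. Fallback: set out from 12 and form the kinetic enol triflate F6 (KN(SiMe3)2, PhNTf2). Convert it by Miyaura borylation (B2pin2, PdCl2(PPh3)2, KOPh) to the alkenyl pinacol boronate F7. Add F7 to 20 under rhodium catalysis ([Rh(cod)Cl]2 with a chiral diene ligand matched to the auxiliary, aq. KOH, dioxane), a 1,4-addition that runs through an alkenylrhodium insertion and not through an organocopper species, and return to the route at 23.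

**Step 13.** Enolisation of the β-branched imide may be incomplete, the C10 stereocentre may work against the auxiliary, and the glyoxylate may oligomerise. Fallback: set out from 23 and cleave the auxiliary with LiOH/H2O2 to the acid F8. Attach the enantiomeric auxiliary ((4R)-4-benzyl-1,3-oxazolidin-2-one, pivaloyl chloride, Et3N, LiCl) to give imide F9. Alkylate its sodium enolate (NaN(SiMe3)2) with tert-butyl bromoacetate to give F10, in which chelate control by the (R)-auxiliary sets C4'. Reduce with LiBH4 to the hydroxy ester F11 and close it with catalytic acid to the lactone F12. Hydroxylate its lithium enolate (LiN(SiMe3)2, 2-(phenylsulfonyl)-3-phenyloxaziridine) anti to the C4' substituent, returning to the route at 28.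

**Step 14.** The α-hydroxy tert-butyl ester may be reduced together with the imide, or the hydride may open the oxazolidinone ring instead of cleaving the exocyclic acyl group. Fallback: set out from 26 and hydrolyse the imide with LiOH/H2O2 at 0 °C to the mono-acid F13. Activate it as the mixed carbonic anhydride (ethyl chloroformate, N-methylmorpholine) and reduce with NaBH4 at −15 °C, which leaves the ester and the alkene untouched, returning to the route at 27.

## Further compounds

F1 | step 1 | trimethyl{[(3S)-2-methyl-3-(prop-1-en-2-yl)cyclopent-1-en-1-yl]oxy}silane | C=C(C)[C@@H]1CCC(O[Si](C)(C)C)=C1C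
F2 | step 1 | lithium (3S)-2-methyl-3-(prop-1-en-2-yl)cyclopent-1-en-1-olate | C=C(C)[C@@H]1CCC(O[Li])=C1C
F3 | step 2 | ethyl 2-{[(1S,2R)-2-(2-hydroxypropan-2-yl)-1-methyl-5-oxocyclopentyl]methyl}prop-2-enoate | O=C1CC[C@@H](C(C)(C)O)[C@]1(C)CC(=C)C(=O)OCC
F4 | step 2 | methyl oxalate of F3 (mixed diester at the tertiary hydroxyl) | O=C1CC[C@@H](C(C)(C)OC(=O)C(=O)OC)[C@]1(C)CC(=C)C(=O)OCC
F5 | step 2 | cesium oxalate of F3 (cesium salt of the oxalate half-ester) | [Cs+].O=C1CC[C@@H](C(C)(C)OC(=O)C([O-])=O)[C@]1(C)CC(=C)C(=O)OCC
F6 | step 12 | 1-[(1S,3aS,7aS)-4,4,7a-trimethyloctahydro-1H-inden-1-yl]ethenyl trifluoromethanesulfonate | C=C(OS(=O)(=O)C(F)(F)F)[C@H]1CC[C@H]2C(C)(C)CCC[C@]12C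
F7 | step 12 | 4,4,5,5-tetramethyl-2-{1-[(1R,3aS,7aR)-4,4,7a-trimethyloctahydro-1H-inden-1-yl]ethenyl}-1,3,2-dioxaborolane | C=C(B1OC(C)(C)C(C)(C)O1)[C@H]1CC[C@H]2C(C)(C)CCC[C@]12C
F8 | step 13 | (3R)-4-{[tert-butyl(diphenyl)silyl]oxy}-3-{1-[(1R,3aS,7aS)-4,4,7a-trimethyloctahydro-1H-inden-1-yl]ethenyl}butanoic acid | C=C([C@H]1CC[C@H]2C(C)(C)CCC[C@]12C)[C@H](CO[Si](c1ccccc1)(c1ccccc1)C(C)(C)C)CC(=O)O
F9 | step 13 | (4R)-4-benzyl-3-[(3R)-4-{[tert-butyl(diphenyl)silyl]oxy}-3-{1-[(1R,3aS,7aS)-4,4,7a-trimethyloctahydro-1H-inden-1-yl]ethenyl}butanoyl]-1,3-oxazolidin-2-one | C=C([C@H]1CC[C@H]2C(C)(C)CCC[C@]12C)[C@H](CO[Si](c1ccccc1)(c1ccccc1)C(C)(C)C)CC(=O)N1[C@H](Cc2ccccc2)COC1=O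
F10 | step 13 | tert-butyl (3R,4R)-3-{[(4R)-4-benzyl-2-oxo-1,3-oxazolidin-3-yl]carbonyl}-4-({[tert-butyl(diphenyl)silyl]oxy}methyl)-5-[(1R,3aS,7aS)-4,4,7a-trimethyloctahydro-1H-inden-1-yl]hex-5-enoate | C=C([C@H]1CC[C@H]2C(C)(C)CCC[C@]12C)[C@H](CO[Si](c1ccccc1)(c1ccccc1)C(C)(C)C)[C@@H](CC(=O)OC(C)(C)C)C(=O)N1[C@H](Cc2ccccc2)COC1=O
F11 | step 13 | tert-butyl (3R,4R)-4-({[tert-butyl(diphenyl)silyl]oxy}methyl)-3-(hydroxymethyl)-5-[(1R,3aS,7aS)-4,4,7a-trimethyloctahydro-1H-inden-1-yl]hex-5-enoate | C=C([C@H]1CC[C@H]2C(C)(C)CCC[C@]12C)[C@H](CO[Si](c1ccccc1)(c1ccccc1)C(C)(C)C)[C@@H](CC(=O)OC(C)(C)C)CO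
F12 | step 13 | (4R)-4-[(2R)-1-{[tert-butyl(diphenyl)silyl]oxy}-3-[(1R,3aS,7aS)-4,4,7a-trimethyloctahydro-1H-inden-1-yl]but-3-en-2-yl]oxolan-2-one | C=C([C@H]1CC[C@H]2C(C)(C)CCC[C@]12C)[C@H](CO[Si](c1ccccc1)(c1ccccc1)C(C)(C)C)[C@@H]1COC(=O)C1
F13 | step 14 | (2S,3R)-2-[(1S)-2-tert-butoxy-1-hydroxy-2-oxoethyl]-3-({[tert-butyl(diphenyl)silyl]oxy}methyl)-4-[(1R,3aS,7aS)-4,4,7a-trimethyloctahydro-1H-inden-1-yl]pent-4-enoic acid | C=C([C@H]1CC[C@H]2C(C)(C)CCC[C@]12C)[C@H](CO[Si](c1ccccc1)(c1ccccc1)C(C)(C)C)[C@H](C(=O)O)[C@H](O)C(=O)OC(C)(C)C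
A1 | alternative 1 | methyl (1S,3aS,7aS)-4,4,7a-trimethyloctahydro-1H-indene-1-carboxylate | COC(=O)[C@H]1CC[C@H]2C(C)(C)CCC[C@]12C
A2 | alternative 1 | (4aS,8aS)-2-diazo-5,5,8a-trimethyloctahydronaphthalen-1(2H)-one | [N-]=[N+]=C1CC[C@H]2C(C)(C)CCC[C@]2(C)C1=O
A3 | alternative 2 | 5-hydroxy analogue of the target with the C3' hydroxyl as tert-butyldimethylsilyl ether (configuration as in the SMILES) | C=C([C@H]1CC[C@H]2C(C)(C)[C@@H](O)CC[C@]12C)[C@H](COC(C)=O)[C@@H]1COC(=O)[C@H]1O[Si](C)(C)C(C)(C)C
A4 | alternative 2 | acyclic (S)-epoxide with an E trisubstituted alkene and a 2-(trimethylsilylmethyl)alkene, carrying the acetoxymethyl group and the silylated hydroxy lactone (configuration as in the SMILES) | CC1(C)O[C@H]1CC/C(C)=C/CC/C=C(\C[Si](C)(C)C)[C@H](COC(C)=O)[C@@H]1COC(=O)[C@H]1O[Si](C)(C)C(C)(C)C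
A5 | alternative 3 | 4-substituted oxolan-2-one lacking the C3' hydroxyl, C11 as tert-butyldimethylsilyl ether (configuration as in the SMILES) | C=C([C@H]1CC[C@H]2C(C)(C)CCC[C@]12C)[C@H](CO[Si](C)(C)C(C)(C)C)[C@@H]1COC(=O)C1
A6 | alternative 3 | 3-substituted cyclobutan-1-one carrying the C10 side chain, C11 as tert-butyldimethylsilyl ether (configuration as in the SMILES) | C=C([C@H]1CC[C@H]2C(C)(C)CCC[C@]12C)[C@H](CO[Si](C)(C)C(C)(C)C)C1CC(=O)C1
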